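The plan rests on cutting the unbranched tridecyl chain at its C6′–C7′ bond, six methylenes out from C2 of the 4H-chromen-4-one (the pyranone ring fused to the fully substituted benzene ring). This sp3–sp3 bond lies far from every functional group, so it can be made last, on the unprotected 5,7-dihydroxy-6,8-dimethylchromone. In one operation a room-temperature B-alkyl Suzuki–Miyaura coupling joins B-heptyl-9-BBN, made in situ from hept-1-ene, to 2-(6-bromohexyl)-5,7-dihydroxy-6,8-dimethylchromone and should deliver the target directly. The bromide comes from polyanion acylation of C-dimethylated phloroacetophenone with 7-bromoheptanoyl chloride and acid cyclodehydration.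

Key step: step 4

Remark: the target has no stereocentre, so no stereocontrol is needed; both phenols are carried unprotected throughout.

Step 1
Reactants: 1 2′,4′,6′-trihydroxyacetophenone (phloroacetophenone)
Product: 2 1-(2,4,6-trihydroxy-3,5-dimethylphenyl)ethan-1-one
Conditions: MeI (2.1 equiv), NaOMe (3.0 equiv), MeOH, 0 °C → reflux
Reagents that add atoms: iodomethane, CI
Why: C-alkylation of an acylphloroglucinol phenoxide (a vinylogous β-triketone anion) at its two free ring carbons C3′ and C5′; limiting MeI to about two equivalents should stop the reaction before geminal methylation dearomatises the ring.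

Step 2
Reactants: 3 7-bromoheptanoic acid
Product: 4 7-bromoheptanoyl chloride
Conditions: (COCl)2 (1.3 equiv), cat. DMF, CH2Cl2, 0 °C → rt; evaporate, use crude
Reagents that add atoms: oxalyl chloride, O=C(Cl)C(=O)Cl
Why: Acid chloride formation through the Vilsmeier-type chloroiminium catalyst; the primary bromide is inert under these conditions.

Step 3
Reactants: 2 1-(2,4,6-trihydroxy-3,5-dimethylphenyl)ethan-1-one, 4 7-bromoheptanoyl chloride
Product: 6 2-(6-bromohexyl)-5,7-dihydroxy-6,8-dimethyl-4H-chromen-4-one, via β-diketone 5 (not isolated)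
Conditions: 2, LiHMDS (5.0 equiv), THF, −78 → −10 °C; 4 (1.0 equiv), −78 °C → rt; then MeOH, conc. HCl (excess), 65 °C
Reagents that add atoms: none
Why: Claisen-type C-acylation of the lithium polyanion of an o-hydroxyacetophenone (any O-acyl product should funnel to the same diketone by Baker–Venkataraman shift), followed by acid-catalysed cyclodehydration of the o-hydroxyaryl β-diketone to the chromone; the two ortho hydroxyls are equivalent by symmetry, so only one chromone can form.

Step 4
Reactants: 6 2-(6-bromohexyl)-5,7-dihydroxy-6,8-dimethyl-4H-chromen-4-one, 7 hept-1-ene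
Product: 9 5,7-dihydroxy-6,8-dimethyl-2-tridecyl-4H-chromen-4-one (target), via B-heptyl-9-BBN 8 (not isolated)
Conditions: 7 (2.2 equiv), 9-BBN (0.5 M in THF, 2.0 equiv), 0 °C → rt, 3 h; then 6, Pd(OAc)2 (5 mol%), PCy3 (10 mol%), K3PO4·H2O (4 equiv), THF, rt, 24 h; aq. NH4Cl (pH ≈ 4) work-up
Reagents that add atoms: none
Why: Anti-Markovnikov hydroboration of hept-1-ene places boron on the terminal carbon; Pd(0)/PCy3 then inserts into the primary C(sp3)–Br bond of 6, the hydroxyborate of 8 transfers its primary heptyl group (the secondary bicyclic B–C bonds do not transfer), and reductive elimination forms the C6′–C7′ bond. The closest known reaction type is the room-temperature Pd/trialkylphosphine B-alkyl Suzuki–Miyaura coupling of primary alkyl bromides that carry β-hydrogens. No ring is closed and no stereocentre is formed. The step needs reductive elimination to outrun β-hydride elimination, which the bulky, electron-rich PCy3 should secure. It also needs chemoselectivity for C–Br over the chromone, which as a β,β-disubstituted vinylogous ester is not expected to react with the trialkylborane or Pd(0). The extra phosphate covers deprotonation of the phenols; the 7-oxide is a delocalised vinylogous carboxylate and the 5-OH is chelated to C4=O, so neither should attack the primary bromide at room temperature in THF.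

Compound list
1 | 2′,4′,6′-trihydroxyacetophenone (phloroacetophenone) | CC(=O)c1c(O)cc(O)cc1O | starting material
2 | 1-(2,4,6-trihydroxy-3,5-dimethylphenyl)ethan-1-one | CC(=O)c1c(O)c(C)c(O)c(C)c1O | intermediate
3 | 7-bromoheptanoic acid | OC(=O)CCCCCCBr | starting material
4 | 7-bromoheptanoyl chloride | ClC(=O)CCCCCCBr | intermediate
5 | 9-bromo-1-(2,4,6-trihydroxy-3,5-dimethylphenyl)nonane-1,3-dione | O=C(CC(=O)CCCCCCBr)c1c(O)c(C)c(O)c(C)c1O | intermediate
6 | 2-(6-bromohexyl)-5,7-dihydroxy-6,8-dimethyl-4H-chromen-4-one | BrCCCCCCc1cc(=O)c2c(O)c(C)c(O)c(C)c2o1 | intermediate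
7 | hept-1-ene | C=CCCCCC | starting material
8 | 9-heptyl-9-borabicyclo[3.3.1]nonane (B-heptyl-9-BBN) | CCCCCCCB1C2CCCC1CCC2 | intermediate
9 | 5,7-dihydroxy-6,8-dimethyl-2-tridecyl-4H-chromen-4-one | CCCCCCCCCCCCCc1cc(=O)c2c(O)c(C)c(O)c(C)c2o1 | target

Total step count: 4. Longest linear sequence: 3 steps (steps 1, 3 and 4, from 1 through 2 and 6 to 9); step 2 is a one-step side branch.

Steps most likely to fail

Step 4. Deprotonation of the phenols by phosphate may precipitate the substrate or tie up the borane as an aryloxyborate, so that transmetalation stalls and β-hydride elimination or protodehalogenation of the alkylpalladium takes over. The fallback forms the same chain bond as an alkene under neutral conditions. It sets out from 2 and comes back at 9. Oct-7-enoic acid and oxalyl chloride (cat. DMF, CH2Cl2) should give oct-7-enoyl chloride F1. Acylation of the LiHMDS polyanion of 2 with it, as in step 3, should give 1-(2,4,6-trihydroxy-3,5-dimethylphenyl)dec-9-ene-1,3-dione F2. F2 is cyclised in the same flask (HCl, MeOH, 65 °C) to 2-(hept-6-en-1-yl)-5,7-dihydroxy-6,8-dimethyl-4H-chromen-4-one F3. Olefin cross-metathesis of F3 with excess oct-1-ene (Hoveyda–Grubbs II, CH2Cl2, 40 °C) should give 5,7-dihydroxy-6,8-dimethyl-2-(tridec-6-en-1-yl)-4H-chromen-4-one F4 as an E/Z mixture of no consequence. Hydrogenation (H2 1 atm, Pd/C, EtOAc, rt) should reduce the isolated disubstituted alkene much faster than the vinylogous-ester C2=C3 bond and give 9.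

Step 3. The tetralithium salt of 2 may be poorly soluble, and the enolisable acid chloride may be diverted by O-acylation or ketene formation, so that C-acylation stays incomplete. The fallback lowers the charge of the nucleophile by protection. It sets out from 2 and comes back at 6. MOMCl (2.2 equiv) and i-Pr2NEt in CH2Cl2 should protect the 4-OH and one ortho OH, leaving the chelated one, to give 1-[2-hydroxy-4,6-bis(methoxymethoxy)-3,5-dimethylphenyl]ethan-1-one F5. Its soluble dianion (LiHMDS, 3 equiv, THF, −78 °C) is acylated with 4 to give 9-bromo-1-[2-hydroxy-4,6-bis(methoxymethoxy)-3,5-dimethylphenyl]nonane-1,3-dione F6. HCl in MeOH at 65 °C should then cyclodehydrate F6 and remove both MOM groups to give 6.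

Step 1. Alkylation may not stop cleanly at two C-methyl groups: geminal methylation with dearomatisation and some O-methylation would erode the material. The fallback installs each methyl as an aminomethyl group, which cannot over-alkylate. It sets out from 1 and comes back at 2. Double Mannich reaction of 1 (aq. formaldehyde, dimethylamine, EtOH, rt) should give 1-{3,5-bis[(dimethylamino)methyl]-2,4,6-trihydroxyphenyl}ethan-1-one F7. Hydrogenolysis of both benzylic C–N bonds (H2, Pd/C, AcOH, 60 °C) should give 2.

Further compounds
F1 | step 4 | oct-7-enoyl chloride | C=CCCCCCC(=O)Cl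
F2 | step 4 | 1-(2,4,6-trihydroxy-3,5-dimethylphenyl)dec-9-ene-1,3-dione | C=CCCCCCC(=O)CC(=O)c1c(O)c(C)c(O)c(C)c1O
F3 | step 4 | 2-(hept-6-en-1-yl)-5,7-dihydroxy-6,8-dimethyl-4H-chromen-4-one | C=CCCCCCc1cc(=O)c2c(O)c(C)c(O)c(C)c2o1
F4 | step 4 | 5,7-dihydroxy-6,8-dimethyl-2-[(E)-tridec-6-en-1-yl]-4H-chromen-4-one (E shown; E/Z mixture expected) | CCCCCC/C=C/CCCCCc1cc(=O)c2c(O)c(C)c(O)c(C)c2o1
F5 | step 3 | 1-[2-hydroxy-4,6-bis(methoxymethoxy)-3,5-dimethylphenyl]ethan-1-one | CC(=O)c1c(O)c(C)c(OCOC)c(C)c1OCOC
F6 | step 3 | 9-bromo-1-[2-hydroxy-4,6-bis(methoxymethoxy)-3,5-dimethylphenyl]nonane-1,3-dione | O=C(CC(=O)CCCCCCBr)c1c(O)c(C)c(OCOC)c(C)c1OCOC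
F7 | step 1 | 1-{3,5-bis[(dimethylamino)methyl]-2,4,6-trihydroxyphenyl}ethan-1-one | CC(=O)c1c(O)c(CN(C)C)c(O)c(CN(C)C)c1O
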